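When should I stop the flask, and how much first product stands in it then?

| flask | substrate | reagent | remark | time |
|---|---|---|---|---|
| zeta | 10 mM | 22 mM | run made earlier |  |
| beta | 40 mM | 22 mM | run made earlier |  |
| flask | 20 mM | 22.0 mM |  | 12 min |

| run | time / min | first product / % | substrate / % |
|---|---|---|---|
| zeta | 1.50 | 17.9 | 80.8 |
| zeta | 2.50 | 23.9 | 70.7 |
| zeta | 4.00 | 31.7 | 60.1 |
| zeta | 6.00 | 34.6 | 52.9 |
| zeta | 10.0 | 38.5 | 39.1 |
| beta | 1.50 | 14.1 | 79.6 |
| beta | 2.50 | 17.2 | 69.2 |
| beta | 4.00 | 14.1 | 62.9 |
| beta | 6.00 | 15.2 | 53.3 |
| beta | 10.0 | 8.4 | 41.3 |

(each reading ± 1 percentage point)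

- the best time, 12 min at the latest, for first product
- the amount of first product, in percent of the substrate charged, at that time

Substrate falls alike at both charges, to 52.9% in zeta and 53.3% in beta at 6.00 min, but first product doesn't. Beta's readings stay near 15.1% up to 6.00 min, and I read that level as a crossing of making and loss. My carried quantity is the ceiling, the amount of first product at which making and loss balance (the intermediate's quasi-steady level), read from beta as 6.06 mM. I assume the same amount at any substrate charge with this reagent charge, which for this flask is 30.3% of the charge. I then let first product follow a first-order lag towards that ceiling, with the fraction of substrate spent as the clock and the ceiling as its constant.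

Left alone, this lag climbs to the end, but beta's 8.4% at 10.0 min reads as a sinking ceiling, so the stopping time is my weak link. I reforge it by scaling beta's highest reading, at 2.50 min, inversely with charge. That gives 5.00 min for this flask and 10.0 min for zeta, whose readings are still climbing at their last. Zeta's readings at 4.00 min and 6.00 min bracket that time, and their mean has 43.5% of the substrate spent. I assume the same for this flask, so the lag gives me 23.1%.

The forecast says 26% at 9 min (range 5 min to 12 min), later than my time and above my amount: “The peak is flat, so its time is poorly fixed.”

The flask peaks at 25.4% at 6.18 min, which is 83.8% of my ceiling. First product is made 2.96 times as fast as it is used up at 1.99 min, and 0.557 times as fast at 12.0 min.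

    substrate + reagent → first product (k = 0.140 M⁻¹ s⁻¹)
    reagent + first product → bis adduct (k = 0.0200 M⁻¹ s⁻¹)
    reagent + bis adduct → tris adduct (k = 0.0760 M⁻¹ s⁻¹)
    2 reagent → homo dimer (k = 0.110 M⁻¹ s⁻¹)
    substrate + first product → side product (k = 0.120 M⁻¹ s⁻¹)

For the neighbour charged with 50 mM of substrate, I reckon a ceiling of 12.1% of its charge. That neighbour gives 13.5% at best, above my ceiling, and at 12.0 min it holds 49.9% of its substrate charge as side product.

(Readings and results were computed from invented constants; noise was put on by code.)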